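Labels: the outer phloroglucinol rings A and E are bonded to rings B and D (axis carbons B1, D1), which are ether-linked through B5 and D5 to central ring C; ring F is the pyrogallol ether. Everything rests on cutting A1–B1 and E1–D1. A single anodic dehydrogenative phenol–arene coupling makes both bonds, joining two molecules of 1,3,5-trimethoxybenzene to a methylated four-ring B–C–D–F core whose only free hydroxyls are B2–OH and D2–OH. It exploits that B1/B3 and D1/D3 are equivalent C–H sites ortho to those hydroxyls, with the para carbons B5 and D5 oxygen-blocked. The core comes from a dichloroquinone (C), two benzyl-masked phenols (B, D) and an aryne (F).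

Key step: step 9

Remark: the target has no stereogenic unit, because rings A and E are symmetric about the biaryl axes. Ring C is numbered C1 (oxygen to B), C3 (lone hydroxyl), C5 (oxygen to D), C6 (oxygen to F).

Step 1
Reactants: 1 2,6-dimethoxy-1,4-benzoquinone
Product: 2 2,6-dimethoxybenzene-1,4-diol
Conditions: Na2S2O4, THF/H2O, rt, under argon
Reagents that add atoms: none
Why: Dithionite reduction of a quinone to its hydroquinone is fast and leaves the methyl ethers untouched.

Step 2
Reactants: 2 2,6-dimethoxybenzene-1,4-diol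
Product: 3 4-(benzyloxy)-2,6-dimethoxyphenol
Conditions: BnBr (1.0 equiv), K2CO3 (1.1 equiv), degassed DMF, 0 °C to rt, under argon
Reagents that add atoms: benzyl bromide BrCc1ccccc1
Why: This Williamson etherification should go to the 4-hydroxyl, which is the more acidic and is unhindered, whereas the 1-hydroxyl lies between two methoxy groups and is hydrogen-bonded to them, and any neutral dibenzyl ether is removed by base extraction.

Step 3
Reactants: 3 4-(benzyloxy)-2,6-dimethoxyphenol (2.05 equiv); 4 2,6-dichloro-1,4-benzoquinone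
Product: 7 2,6-bis[4-(benzyloxy)-2,6-dimethoxyphenoxy]benzene-1,4-diol, via monoaryloxy chloroquinone 5 (not isolated), via bis(aryloxy)quinone 6 (not isolated)
Conditions: Cs2CO3 (2.2 equiv), dry MeCN, 0 °C to rt, under argon; then aq Na2S2O4, EtOAc, rt
Reagents that add atoms: none
Why: Twofold addition–elimination (vinylogous acyl substitution) of the phenoxide at the two chlorine-bearing quinone carbons, the classical entry to aryloxyquinones, should build both crowded diaryl ethers without a metal, and the reductive work-up converts the base-sensitive quinone directly into the hydroquinone.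

Step 4
Reactants: 7 2,6-bis[4-(benzyloxy)-2,6-dimethoxyphenoxy]benzene-1,4-diol
Product: 8 2,6-bis[4-(benzyloxy)-2,6-dimethoxyphenoxy]-4-methoxyphenol
Conditions: MeI (1.05 equiv), K2CO3 (1.1 equiv), degassed acetone, rt, under argon
Reagents that add atoms: iodomethane CI
Why: Williamson methylation with one equivalent of MeI should take the exposed C3 hydroxyl, since the C6 hydroxyl is buried between two ortho-disubstituted aryloxy groups and is hydrogen-bonded to their oxygens.

Step 5
Reactants: 9 3,4,5-trimethoxyphenol
Product: 10 2-bromo-3,4,5-trimethoxyphenol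
Conditions: NBS (1.0 equiv), MeCN, −20 °C to 0 °C
Reagents that add atoms: N-bromosuccinimide O=C1CCC(=O)N1Br
Why: In this electrophilic aromatic bromination the two open positions of 9 are equivalent and both ortho to the hydroxyl, so one equivalent of NBS at low temperature should give a single monobromide.

Step 6
Reactants: 10 2-bromo-3,4,5-trimethoxyphenol
Product: 13 3,4,5-trimethoxy-2-(trimethylsilyl)phenyl trifluoromethanesulfonate, via bromoaryl silyl ether 11 (not isolated), via lithium silylphenoxide 12 (not isolated)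
Conditions: HMDS, THF, 65 °C, then evaporation; n-BuLi, THF, −78 °C; then Tf2O, −78 °C to rt
Reagents that add atoms: hexamethyldisilazane C[Si](C)(C)N[Si](C)(C)C; trifluoromethanesulfonic anhydride O=S(=O)(OS(=O)(=O)C(F)(F)F)C(F)(F)F
Why: O-silylation, bromine–lithium exchange, a 1,3 oxygen-to-carbon silyl shift (retro-Brook rearrangement) and triflation of the released phenoxide form the standard one-flask entry to ortho-silylaryl triflate aryne precursors.

Step 7
Reactants: 8 2,6-bis[4-(benzyloxy)-2,6-dimethoxyphenoxy]-4-methoxyphenol; 13 3,4,5-trimethoxy-2-(trimethylsilyl)phenyl trifluoromethanesulfonate (1.5 equiv)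
Product: 15 1,3-bis[4-(benzyloxy)-2,6-dimethoxyphenoxy]-5-methoxy-2-(3,4,5-trimethoxyphenoxy)benzene, via 3,4,5-trimethoxybenzyne 14 (not isolated)
Conditions: CsF (4 equiv), MeCN, rt
Reagents that add atoms: none
Why: In this aryne O-arylation fluoride-induced 1,2-elimination releases 14, and the phenoxide of 8 adds to the aryne carbon remote from the flanking methoxy group (inductive and distortion control), so protonation leaves only the 3,4,5-trimethoxyphenyl ether, the aryne being small enough to reach the crowded C6 oxygen under non-oxidising conditions.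

Step 8
Reactants: 15 1,3-bis[4-(benzyloxy)-2,6-dimethoxyphenoxy]-5-methoxy-2-(3,4,5-trimethoxyphenoxy)benzene
Product: 16 4,4'-{[5-methoxy-2-(3,4,5-trimethoxyphenoxy)-1,3-phenylene]bis(oxy)}bis(3,5-dimethoxyphenol)
Conditions: H2 (1 atm), Pd/C, EtOAc/MeOH, rt
Reagents that add atoms: none
Why: Catalytic hydrogenolysis cleaves only the two benzylic C–O bonds, because diaryl and aryl methyl ethers are inert, and so frees exactly B2–OH and D2–OH.

Step 9
Reactants: 16 4,4'-{[5-methoxy-2-(3,4,5-trimethoxyphenoxy)-1,3-phenylene]bis(oxy)}bis(3,5-dimethoxyphenol); 17 1,3,5-trimethoxybenzene (20 equiv)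
Product: 19 5,5''-{[5-methoxy-2-(3,4,5-trimethoxyphenoxy)-1,3-phenylene]bis(oxy)}bis(2',4,4',6,6'-pentamethoxybiphenyl-2-ol), via five-ring monocoupled bisphenol 18 (not isolated)
Conditions: boron-doped diamond anode, Ni cathode, undivided cell, Et3NMe O3SOMe (0.1 M), dry HFIP without additive, constant current 4.7 mA cm−2, 4.4 F per mol of 16, rt
Reagents that add atoms: none
Why: Each free phenol (B2–OH, D2–OH), the most easily oxidised site present, should lose one electron and its proton at the diamond anode to give an HFIP-solvated phenoxyl radical with spin at B1/B3 (D1/D3) and at the oxygen-bearing B5 (D5); 17 then attacks the open ortho carbon through one of its three equivalent C–H positions, and a second electron transfer, proton loss and tautomerisation restore both aromatic rings while protons are reduced to H2 at the cathode. The closest known reaction type is the anodic dehydrogenative phenol–arene cross-coupling at boron-doped diamond in fluorinated alcohols, applied here once per arm by way of 18. The step closes no ring and creates no stereogenic unit, since rings A and E are symmetric about the new axes. Site selectivity comes from the substrate: only rings B and D carry a free hydroxyl, B1 and B3 (D1 and D3) are identical by local symmetry, and para coupling is excluded by the ether oxygen at B5 (D5). Partner selectivity over the open C–H sites of rings F, C and unoxidised B/D relies on the large excess of the more nucleophilic 17, on dilution of 16 and on HFIP hydrogen bonding that damps the phenol as a nucleophile, and a hole formed on ring F should drain to the neighbouring phenol. Water and methanol are kept out because ipso attack of an oxygen nucleophile at B5 or D5 would expel ring C, and the charge is held just above 4 F per mole so that the twisted, hindered product is neither arylated at B3/D3 nor oxidised further.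

Step 10
Reactants: 19 5,5''-{[5-methoxy-2-(3,4,5-trimethoxyphenoxy)-1,3-phenylene]bis(oxy)}bis(2',4,4',6,6'-pentamethoxybiphenyl-2-ol)
Product: 20 3,3''-{[5-hydroxy-2-(3,4,5-trihydroxyphenoxy)-1,3-phenylene]bis(oxy)}bis(biphenyl-2,2',4,4',6,6'-hexol) (CNP0279880.0)
Conditions: BBr3 (40 equiv), CH2Cl2, −78 °C to rt, under argon; then H2O, 0 °C; Sephadex LH-20 with degassed MeOH
Reagents that add atoms: none
Why: Lewis-acid aryl methyl ether cleavage with a large excess of BBr3 should remove all fourteen methyl groups while the diaryl ether and biaryl bonds stay intact at or below room temperature, and hot protic acids are avoided because 2,2'-dihydroxybiaryls of this type can close to dibenzofurans.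

Compound list
1 | 2,6-dimethoxy-1,4-benzoquinone | COC1=CC(=O)C=C(OC)C1=O | starting material
2 | 2,6-dimethoxybenzene-1,4-diol | COc1cc(O)cc(OC)c1O | intermediate
3 | 4-(benzyloxy)-2,6-dimethoxyphenol | COc1cc(OCc2ccccc2)cc(OC)c1O | intermediate
4 | 2,6-dichloro-1,4-benzoquinone | O=C1C=C(Cl)C(=O)C(Cl)=C1 | starting material
5 | 2-[4-(benzyloxy)-2,6-dimethoxyphenoxy]-6-chloro-1,4-benzoquinone | O=C1C=C(Cl)C(=O)C(Oc2c(OC)cc(OCc3ccccc3)cc2OC)=C1 | intermediate
6 | 2,6-bis[4-(benzyloxy)-2,6-dimethoxyphenoxy]-1,4-benzoquinone | O=C1C=C(Oc2c(OC)cc(OCc3ccccc3)cc2OC)C(=O)C(Oc2c(OC)cc(OCc3ccccc3)cc2OC)=C1 | intermediate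
7 | 2,6-bis[4-(benzyloxy)-2,6-dimethoxyphenoxy]benzene-1,4-diol | Oc1cc(Oc2c(OC)cc(OCc3ccccc3)cc2OC)c(O)c(Oc2c(OC)cc(OCc3ccccc3)cc2OC)c1 | intermediate
8 | 2,6-bis[4-(benzyloxy)-2,6-dimethoxyphenoxy]-4-methoxyphenol | COc1cc(Oc2c(OC)cc(OCc3ccccc3)cc2OC)c(O)c(Oc2c(OC)cc(OCc3ccccc3)cc2OC)c1 | intermediate
9 | 3,4,5-trimethoxyphenol | COc1cc(O)cc(OC)c1OC | starting material
10 | 2-bromo-3,4,5-trimethoxyphenol | COc1cc(O)c(Br)c(OC)c1OC | intermediate
11 | (2-bromo-3,4,5-trimethoxyphenoxy)trimethylsilane | COc1cc(O[Si](C)(C)C)c(Br)c(OC)c1OC | intermediate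
12 | lithium 3,4,5-trimethoxy-2-(trimethylsilyl)phenoxide | [Li+].[O-]c1cc(OC)c(OC)c(OC)c1[Si](C)(C)C | intermediate
13 | 3,4,5-trimethoxy-2-(trimethylsilyl)phenyl trifluoromethanesulfonate | COc1cc(OS(=O)(=O)C(F)(F)F)c([Si](C)(C)C)c(OC)c1OC | intermediate
14 | 3,4,5-trimethoxybenzyne (1,2-didehydro-3,4,5-trimethoxybenzene) | COC1=CC#CC(OC)=C1OC | intermediate
15 | 1,3-bis[4-(benzyloxy)-2,6-dimethoxyphenoxy]-5-methoxy-2-(3,4,5-trimethoxyphenoxy)benzene | COc1cc(Oc2c(OC)cc(OCc3ccccc3)cc2OC)c(Oc2cc(OC)c(OC)c(OC)c2)c(Oc2c(OC)cc(OCc3ccccc3)cc2OC)c1 | intermediate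
16 | four-ring core bisphenol, 4,4'-{[5-methoxy-2-(3,4,5-trimethoxyphenoxy)-1,3-phenylene]bis(oxy)}bis(3,5-dimethoxyphenol) | COc1cc(Oc2c(OC)cc(O)cc2OC)c(Oc2cc(OC)c(OC)c(OC)c2)c(Oc2c(OC)cc(O)cc2OC)c1 | intermediate
17 | 1,3,5-trimethoxybenzene | COc1cc(OC)cc(OC)c1 | starting material
18 | five-ring monocoupled bisphenol (16 bearing a 2,4,6-trimethoxyphenyl group at B1 only) | COc1cc(Oc2c(OC)cc(O)c(-c3c(OC)cc(OC)cc3OC)c2OC)c(Oc2cc(OC)c(OC)c(OC)c2)c(Oc2c(OC)cc(O)cc2OC)c1 | intermediate
19 | six-ring tetradecamethyl ether with free B2 and D2 hydroxyls, 5,5''-{[5-methoxy-2-(3,4,5-trimethoxyphenoxy)-1,3-phenylene]bis(oxy)}bis(2',4,4',6,6'-pentamethoxybiphenyl-2-ol) | COc1cc(Oc2c(OC)cc(O)c(-c3c(OC)cc(OC)cc3OC)c2OC)c(Oc2cc(OC)c(OC)c(OC)c2)c(Oc2c(OC)cc(O)c(-c3c(OC)cc(OC)cc3OC)c2OC)c1 | intermediate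
20 | CNP0279880.0, 3,3''-{[5-hydroxy-2-(3,4,5-trihydroxyphenoxy)-1,3-phenylene]bis(oxy)}bis(biphenyl-2,2',4,4',6,6'-hexol) | Oc1cc(O)c(-c2c(O)cc(O)c(Oc3cc(O)cc(Oc4c(O)cc(O)c(-c5c(O)cc(O)cc5O)c4O)c3Oc3cc(O)c(O)c(O)c3)c2O)c(O)c1 | target

Total step count: 10. Longest linear sequence: 8 (steps 1–4 and 7–10). Steps 5 and 6 form the side branch to the aryne precursor.

Steps most likely to fail

1. Step 9.
- What may go wrong: over-oxidation with ipso attack at B5/D5 and loss of ring C, self-coupling through the electron-rich rings of the substrate, or stalling after the first arm.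
- Fallback: it sets out from 16. Phenol-directed ortho-bromination (NBS 2 equiv, catalytic i-Pr2NH, CH2Cl2, −78 °C to 0 °C) should give 4,4'-{[5-methoxy-2-(3,4,5-trimethoxyphenoxy)-1,3-phenylene]bis(oxy)}bis(2-bromo-3,5-dimethoxyphenol) F1.
- A twofold Suzuki–Miyaura coupling follows with purchased 2,4,6-trimethoxyphenylboronic acid F2 (Pd(OAc)2, SPhos, K3PO4, toluene/H2O, 100 °C). This ligand class is established for tetra-ortho-substituted biaryls.
- The coupling forms the same A1–B1 and E1–D1 bonds and comes back to the route at 19.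

2. Step 3.
- What may go wrong: single-electron transfer from the very electron-rich phenoxide to the quinone, conjugate addition at the unsubstituted quinone carbons instead of chloride displacement, or base-induced degradation of the haloquinone.
- Fallback: it sets out from 3 and 13 and replaces the quinone by an aryl dihalide. Purchased 2,6-dibromo-4-methoxyphenol F3 is O-arylated with the aryne released from 13 (CsF, MeCN, rt) to give 1,3-dibromo-5-methoxy-2-(3,4,5-trimethoxyphenoxy)benzene F4.
- A twofold Ullmann ether synthesis of this dibromide with 3 (CuI, picolinic acid, K3PO4, DMSO, 100 °C) comes back to the route at 15, bypassing steps 3, 4 and 7.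

3. Step 10.
- What may go wrong: incomplete cleavage because partly demethylated borates precipitate, and air oxidation of the free polyphenol during purification.
- Fallback: it sets out from 19 and works by derivatising, purifying and releasing. The crude BBr3 product is peracetylated (Ac2O, pyridine, rt) to the hexadecaacetate of the target F5.
- The hexadecaacetate is stable to air and can be chromatographed on silica, so that under-cleaved material can be separated and resubmitted.
- Acid-catalysed methanolysis (catalytic HCl from AcCl in degassed MeOH, rt to 40 °C) gives only volatile side products and comes back to the route at 20 by simple evaporation.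

Further compounds
F1 | step 9 | 4,4'-{[5-methoxy-2-(3,4,5-trimethoxyphenoxy)-1,3-phenylene]bis(oxy)}bis(2-bromo-3,5-dimethoxyphenol) | COc1cc(Oc2c(OC)cc(O)c(Br)c2OC)c(Oc2cc(OC)c(OC)c(OC)c2)c(Oc2c(OC)cc(O)c(Br)c2OC)c1
F2 | step 9 | 2,4,6-trimethoxyphenylboronic acid (purchased) | COc1cc(OC)c(B(O)O)c(OC)c1
F3 | step 3 | 2,6-dibromo-4-methoxyphenol (purchased) | COc1cc(Br)c(O)c(Br)c1
F4 | step 3 | 1,3-dibromo-5-methoxy-2-(3,4,5-trimethoxyphenoxy)benzene | COc1cc(Br)c(Oc2cc(OC)c(OC)c(OC)c2)c(Br)c1
F5 | step 10 | hexadecaacetate of the target | CC(=O)Oc1cc(OC(C)=O)c(-c2c(OC(C)=O)cc(OC(C)=O)c(Oc3cc(OC(C)=O)cc(Oc4c(OC(C)=O)cc(OC(C)=O)c(-c5c(OC(C)=O)cc(OC(C)=O)cc5OC(C)=O)c4OC(C)=O)c3Oc3cc(OC(C)=O)c(OC(C)=O)c(OC(C)=O)c3)c2OC(C)=O)c(OC(C)=O)c1
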